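## Analysis of the target

The target 19 is a C25 bicyclic sesterterpenoid; labdane-type numbering is used for the decalin (ring A: C1–C5 and C10; ring B: C5–C10; C17 on C8, C18 and C19 on C4, C20 on C10), C11–C16 for the chain (C16 is the hydroxymethyl carbon on C13) and O1'–C5' for the lactone. Rings A and B form a trans-fused decalin with a gem-dimethyl carbon C4, an angular methyl on C10 and a tetrasubstituted C8=C9 alkene in ring B that carries the C17 methyl and the C11–C12 ethano tether. The tether ends at C13 of a 2-substituted allylic alcohol whose C13=C14 bond is conjugated through C14–C15 with the exocyclic C15=C5' bond of a 4'-methylbutenolide. There are only two stereocentres, C5 (S) and the quaternary C10 (S); they are adjacent, trans to each other (H5 α, C20 β, normal labdane series) and sit in a hydrocarbon region with no heteroatom that could direct their formation. Two alkenes are stereogenic: C13=C14 is E (C16 trans to C15, so C12 is cis to C15) and C15=C5' is Z (O1' cis to C14). Sensitive groups are the cross-conjugated trienyl enol lactone (base, nucleophiles, light, strong acid), the primary allylic alcohol and the electron-rich tetrasubstituted alkene. The difficulty lies in setting the absolute configuration of the unfunctionalised decalin, in placing the ring B alkene at C8=C9 rather than C7=C8 or C8=C17, and in fixing the C13=C14 geometry while the fragile lactone is brought in late. The feature that invites the key move is the homoallylic array C8=C9–C11–C12: it is the retron of a cyclopropylcarbinyl-to-homoallyl opening, and the cation it needs at C8 is exactly the one at which a labdane-type cation–olefin bicyclisation ends, so C9, C11 and C12 can be a cyclopropane in an acyclic precursor.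

## Retrosynthetic reasoning

**19 to 18, then C15=C5'.** The free C16 alcohol is unmasked last from silyl ether 18. The ylidene bond C15=C5' of 18 is cut to enal 14 and the intact lactone 15. This brings in the most fragile unit late and in one operation (vinylogous aldol addition and elimination via 16 and 17). The Z geometry is thermodynamic, because the C4' methyl clashes with C14 in the E isomer.

**14 to 12.** Enal 14 is traced through allylic alcohol 13 to enoate 12. This is a plain adjustment of oxidation level at C15 and leaves the C13=C14 geometry untouched.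

**C12–C13.** Enoate 12 is cut between the sp3 carbon C12 and the sp2 carbon C13, giving homoallylic chloride 5 (nucleophile, via Grignard reagent 11) and Z-enol triflate 10 (electrophile). The cut is placed here because the C13=C14 geometry can then be set in a small acyclic fragment and transferred with retention. The triflate oxygen cis to the ester in 10 becomes C12 cis to C15 in 12.

**Triflate 10.** It comes from β-keto ester 8 through the chelated enolate 9, and 8 from aldehyde 6 and diazo ester 7. The silyl ether that becomes the C16 oxygen is present from the start.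

**Key disconnection, 5 to 4.** In 5 the bonds C4–C5 and C9–C10 and the C12–Cl bond are cut, and a C9–C12 bond is restored, so that C9, C11 and C12 become a cyclopropylidene unit. The precursor 4 is an achiral, acyclic C16 triene with no stereocentre and no ring other than the cyclopropane. The forward reaction has to initiate at C3 with a chiral proton source, close rings A and B, and end by halide opening of the cyclopropylcarbinyl cation at C8. This sets both stereocentres, fixes the tetrasubstituted C8=C9 alkene without regioisomers, and delivers the C12 handle.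

**4 to 1 and 2.** The cyclopropylidene alkene is cut by a Wittig disconnection to commercial ketone 1 and phosphonium salt 2 (via ylide 3). The key-step precursor therefore costs one step.

## Alternatives that were turned down

**Alternative 1:** the textbook chiral-pool route. Commercial (+)-sclareolide A1 already holds rings A and B and both stereocentres. The forward key operations would be acid-mediated lactone opening with dehydration and alkene equilibration to the C8=C9 isomer, reduction and bromination to the homoallylic bromide A2, followed by the same C12–C13 coupling. It was turned down as the main plan because it builds nothing of the skeleton and sets no stereocentre. The alkene position is reached only by equilibrating three regioisomers, and it needs three to four functional-group steps for what the chosen key step gives in one. It is kept only as the safety net for step 2.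

**Alternative 2:** disconnection at C9–C11. The (S)-Wieland–Miescher ketone A3 would be converted into the bicyclic ketone A4. Its enol triflate A5 forms only towards C8 because C10 is quaternary, and a B-alkyl Suzuki coupling with a complete C11–C16 side-chain borane would follow. It was turned down on step economy and on mechanism. A4 needs about eight steps from A3 (reductive gem-dimethylation, removal of the C3 oxygen, α-methylation). The coupling would take place at a tetrasubstituted triflate flanked by the quaternary C10 and the C8 methyl, the slowest case for oxidative addition and transmetallation. The side-chain alkyl metal would need its own multi-step synthesis.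

**Alternative 3:** epoxide-initiated bicyclisation. The (S)-epoxide A6 of triene 4 (made from 1 by asymmetric dihydroxylation, mesylation, ring closure and the same Wittig reaction) would be cyclised with a Lewis acid to the 3β-hydroxy chloride A7. This would make the site of initiation and the absolute configuration secure. It was turned down because it spends three steps to install and two steps (Barton–McCombie deoxygenation) to remove a C3 oxygen that the target does not have. This roughly triples the cost of reaching chloride 5.

Key step: step 2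

Assumption: the (R)-configured binaphthol-ether acid is taken to induce the (5S,10S) series here, as it does with homofarnesyl substrates; if the sense were reversed on this substrate, the (S)-acid would be used with no other change.

## Route

**Step 1**
Reactants: 1 (E)-geranylacetone [(5E)-6,10-dimethylundeca-5,9-dien-2-one]; 2 cyclopropyltriphenylphosphonium bromide
Product: 4 [(5E)-6,10-dimethylundeca-5,9-dien-2-ylidene]cyclopropane, via cyclopropylidenetriphenylphosphorane 3 (not isolated)
Conditions: NaH, tris[2-(2-methoxyethoxy)ethyl]amine (10 mol%), THF, 62 °C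
Reagents that add atoms: none
Why: Wittig olefination with the non-stabilised cyclopropylidene ylide 3; the phase-transfer amine keeps the ylide in solution so that addition should outrun enolisation of the methyl ketone; no stereocentre is formed and the existing E-alkene is not touched.

**Step 2**
Reactants: 4 [(5E)-6,10-dimethylundeca-5,9-dien-2-ylidene]cyclopropane
Product: 5 (4aS,8aS)-5-(2-chloroethyl)-1,1,4a,6-tetramethyl-1,2,3,4,4a,7,8,8a-octahydronaphthalene
Conditions: (R)-2'-[(2-fluorobenzyl)oxy]-1,1'-binaphthalen-2-ol·SnCl4 (preformed, 2 equiv), toluene, −78 °C, then −40 °C; aq. NaHCO3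
Reagents that add atoms: tin tetrachloride (chloride source), Cl[Sn](Cl)(Cl)Cl
Why: Proposed new method: an alkylidenecyclopropane has not been shown as the terminator of an enantioselective proton-initiated polyene bicyclisation; the reasoning is that the C10 cation must attack the ring carbon C9 because only this gives a tertiary, cyclopropyl-stabilised cation at C8, which a halide then opens in the homoallyl sense, and the closest known reaction types are the cyclisation of homofarnesol and homo(polyprenyl)arenes by chiral binaphthol-ether·SnCl4 acids and the TiCl4-mediated Prins-type reactions of alkylidenecyclopropanes that end in homoallylic chlorides (Julia-type cyclopropylcarbinyl-to-homoallyl opening). Mechanism: the tin-activated naphthol proton adds to C3 of the terminal trisubstituted alkene, C5 of the E-alkene captures the C4 cation, C9 captures the C10 cation, and chloride from the stannate attacks C12 with cleavage of the C9–C12 cyclopropane bond. Ring A closes 6-endo-trig and ring B closes 6-endo-trig, both through chair-like folds. The trans relation of C5 and C10 follows from antiperiplanar addition across the E-configured C5=C10 alkene, and their absolute configuration is set by the chiral acid in the face-selective protonation and first ring closure. No stereocentre arises at C8 or C9, since both end up sp2, so the step needs no control there. The first selectivity needed is protonation at the terminal alkene rather than at the alkylidenecyclopropane, which the least hindered prenyl terminus and the bulk of the acid should secure. The second is the fate of the C8 cation: tertiary chloride and cyclobutyl products can re-ionise under SnCl4 whereas the primary homoallylic chloride cannot, so the material should funnel to 5 with release of the ring strain.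

**Step 3**
Reactants: 6 (tert-butyldimethylsilyloxy)acetaldehyde; 7 ethyl diazoacetate
Product: 8 ethyl 4-[(tert-butyldimethylsilyl)oxy]-3-oxobutanoate
Conditions: SnCl2 (10 mol%), CH2Cl2, rt
Reagents that add atoms: none
Why: Roskamp reaction: tin dichloride-catalysed addition of the diazo ester to the aldehyde, 1,2-hydride shift and loss of nitrogen give the β-keto ester directly; no stereocentre is formed.

**Step 4**
Reactants: 8 ethyl 4-[(tert-butyldimethylsilyl)oxy]-3-oxobutanoate
Product: 10 ethyl (2Z)-4-[(tert-butyldimethylsilyl)oxy]-3-{[(trifluoromethyl)sulfonyl]oxy}but-2-enoate, via sodium enolate 9 (not isolated)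
Conditions: NaH, Et2O, 0 °C; then Tf2O, 0 °C
Reagents that add atoms: trifluoromethanesulfonic anhydride, O=S(=O)(OS(=O)(=O)C(F)(F)F)C(F)(F)F
Why: Deprotonation between the two carbonyls gives the sodium-chelated Z-enolate 9, and O-sulfonylation traps this geometry, so the triflate oxygen sits cis to the ester; this is the geometry that later places C12 cis to C15.

**Step 5**
Reactants: 5 (4aS,8aS)-5-(2-chloroethyl)-1,1,4a,6-tetramethyl-1,2,3,4,4a,7,8,8a-octahydronaphthalene; 10 ethyl (2Z)-4-[(tert-butyldimethylsilyl)oxy]-3-{[(trifluoromethyl)sulfonyl]oxy}but-2-enoate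
Product: 12 ethyl (2E)-4-[(tert-butyldimethylsilyl)oxy]-3-{2-[(4aS,8aS)-2,5,5,8a-tetramethyl-3,4,4a,5,6,7,8,8a-octahydronaphthalen-1-yl]ethyl}but-2-enoate, via Grignard reagent 11 (not isolated)
Conditions: Mg turnings (I2 cat.), THF, 60 °C; then 10, Fe(acac)3 (5 mol%), THF/NMP, −30 °C
Reagents that add atoms: none
Why: Magnesium insertion into the primary chloride, then Fe(acac)3-catalysed Kumada-type coupling of the alkyl Grignard reagent with the enol triflate of a β-keto ester, which is fast at low temperature, tolerates the ester and proceeds with retention; C12 therefore ends cis to the ester carbon C15 and C16 trans to it (E by priority).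

**Step 6**
Reactants: 12 ethyl (2E)-4-[(tert-butyldimethylsilyl)oxy]-3-{2-[(4aS,8aS)-2,5,5,8a-tetramethyl-3,4,4a,5,6,7,8,8a-octahydronaphthalen-1-yl]ethyl}but-2-enoate
Product: 13 (2E)-4-[(tert-butyldimethylsilyl)oxy]-3-{2-[(4aS,8aS)-2,5,5,8a-tetramethyl-3,4,4a,5,6,7,8,8a-octahydronaphthalen-1-yl]ethyl}but-2-en-1-ol
Conditions: i-Bu2AlH (2.5 equiv), CH2Cl2, −78 °C; aq. potassium sodium tartrate
Reagents that add atoms: none
Why: 1,2-Reduction of the conjugated ester to the allylic alcohol by the aluminium hydride; the silyl ether and both alkenes are inert and the alkene geometry is kept.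

**Step 7**
Reactants: 13 (2E)-4-[(tert-butyldimethylsilyl)oxy]-3-{2-[(4aS,8aS)-2,5,5,8a-tetramethyl-3,4,4a,5,6,7,8,8a-octahydronaphthalen-1-yl]ethyl}but-2-en-1-ol
Product: 14 (2E)-4-[(tert-butyldimethylsilyl)oxy]-3-{2-[(4aS,8aS)-2,5,5,8a-tetramethyl-3,4,4a,5,6,7,8,8a-octahydronaphthalen-1-yl]ethyl}but-2-enal
Conditions: MnO2 (excess), CH2Cl2, rt
Reagents that add atoms: none
Why: Allylic oxidation with manganese dioxide under neutral conditions; it is selective for the allylic alcohol and should not isomerise the trisubstituted alkene.

**Step 8**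
Reactants: 14 (2E)-4-[(tert-butyldimethylsilyl)oxy]-3-{2-[(4aS,8aS)-2,5,5,8a-tetramethyl-3,4,4a,5,6,7,8,8a-octahydronaphthalen-1-yl]ethyl}but-2-enal; 15 4-methylfuran-2(5H)-one
Product: 18 (5Z)-5-[(2E)-4-[(tert-butyldimethylsilyl)oxy]-3-{2-[(4aS,8aS)-2,5,5,8a-tetramethyl-3,4,4a,5,6,7,8,8a-octahydronaphthalen-1-yl]ethyl}but-2-en-1-ylidene]-4-methylfuran-2(5H)-one, via silyloxyfuran 16 (not isolated), via aldol silyl ether 17 (not isolated)
Conditions: 15, TBSOTf (1.3 equiv), i-Pr2NEt, CH2Cl2, 0 °C; then 14, −78 °C; then DBU, −78 °C to rt
Reagents that add atoms: none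
Why: Vinylogous Mukaiyama aldol addition of C5 of the preformed silyloxyfuran 16 to the silyl-activated aldehyde gives 17, and DBU then removes silanolate by an E1cB elimination; the Z geometry at C15=C5' is the thermodynamic one because the C4' methyl clashes with C14 in the E isomer.

**Step 9**
Reactants: 18 (5Z)-5-[(2E)-4-[(tert-butyldimethylsilyl)oxy]-3-{2-[(4aS,8aS)-2,5,5,8a-tetramethyl-3,4,4a,5,6,7,8,8a-octahydronaphthalen-1-yl]ethyl}but-2-en-1-ylidene]-4-methylfuran-2(5H)-one
Product: 19 (5Z)-5-[(2E)-4-hydroxy-3-{2-[(4aS,8aS)-2,5,5,8a-tetramethyl-3,4,4a,5,6,7,8,8a-octahydronaphthalen-1-yl]ethyl}but-2-en-1-ylidene]-4-methylfuran-2(5H)-one (CNP0288110.2)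
Conditions: HF·pyridine, pyridine, THF, 0 °C
Reagents that add atoms: none
Why: Fluoride cleavage of the primary silyl ether under buffered, weakly acidic conditions, which should spare the enol lactone and the triene geometry.

## Compound list

1 | (E)-geranylacetone, (5E)-6,10-dimethylundeca-5,9-dien-2-one | CC(C)=CCC/C(C)=C/CCC(C)=O | starting material
2 | cyclopropyltriphenylphosphonium bromide | [Br-].C1CC1[P+](c1ccccc1)(c1ccccc1)c1ccccc1 | starting material
3 | cyclopropylidenetriphenylphosphorane | C1CC1=P(c1ccccc1)(c1ccccc1)c1ccccc1 | intermediate (not isolated)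
4 | [(5E)-6,10-dimethylundeca-5,9-dien-2-ylidene]cyclopropane | CC(C)=CCC/C(C)=C/CCC(C)=C1CC1 | intermediate
5 | (4aS,8aS)-5-(2-chloroethyl)-1,1,4a,6-tetramethyl-1,2,3,4,4a,7,8,8a-octahydronaphthalene | ClCCC1=C(C)CC[C@H]2C(C)(C)CCC[C@]12C | intermediate
6 | (tert-butyldimethylsilyloxy)acetaldehyde | CC(C)(C)[Si](C)(C)OCC=O | starting material
7 | ethyl diazoacetate | CCOC(=O)C=[N+]=[N-] | starting material
8 | ethyl 4-[(tert-butyldimethylsilyl)oxy]-3-oxobutanoate | CCOC(=O)CC(=O)CO[Si](C)(C)C(C)(C)C | intermediate
9 | sodium (Z)-enolate of 8, sodium (2Z)-1-[(tert-butyldimethylsilyl)oxy]-4-ethoxy-4-oxobut-2-en-2-olate | CCOC(=O)/C=C(\[O-])CO[Si](C)(C)C(C)(C)C.[Na+] | intermediate (not isolated)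
10 | ethyl (2Z)-4-[(tert-butyldimethylsilyl)oxy]-3-{[(trifluoromethyl)sulfonyl]oxy}but-2-enoate | CCOC(=O)/C=C(\OS(=O)(=O)C(F)(F)F)CO[Si](C)(C)C(C)(C)C | intermediate
11 | {2-[(4aS,8aS)-2,5,5,8a-tetramethyl-3,4,4a,5,6,7,8,8a-octahydronaphthalen-1-yl]ethyl}magnesium chloride | Cl[Mg]CCC1=C(C)CC[C@H]2C(C)(C)CCC[C@]12C | intermediate (not isolated)
12 | ethyl (2E)-4-[(tert-butyldimethylsilyl)oxy]-3-{2-[(4aS,8aS)-2,5,5,8a-tetramethyl-3,4,4a,5,6,7,8,8a-octahydronaphthalen-1-yl]ethyl}but-2-enoate | CCOC(=O)/C=C(/CO[Si](C)(C)C(C)(C)C)CCC1=C(C)CC[C@H]2C(C)(C)CCC[C@]12C | intermediate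
13 | (2E)-4-[(tert-butyldimethylsilyl)oxy]-3-{2-[(4aS,8aS)-2,5,5,8a-tetramethyl-3,4,4a,5,6,7,8,8a-octahydronaphthalen-1-yl]ethyl}but-2-en-1-ol | OC/C=C(/CO[Si](C)(C)C(C)(C)C)CCC1=C(C)CC[C@H]2C(C)(C)CCC[C@]12C | intermediate
14 | (2E)-4-[(tert-butyldimethylsilyl)oxy]-3-{2-[(4aS,8aS)-2,5,5,8a-tetramethyl-3,4,4a,5,6,7,8,8a-octahydronaphthalen-1-yl]ethyl}but-2-enal | O=C/C=C(/CO[Si](C)(C)C(C)(C)C)CCC1=C(C)CC[C@H]2C(C)(C)CCC[C@]12C | intermediate
15 | 4-methylfuran-2(5H)-one | CC1=CC(=O)OC1 | starting material
16 | tert-butyldimethyl[(4-methylfuran-2-yl)oxy]silane | Cc1coc(O[Si](C)(C)C(C)(C)C)c1 | intermediate (not isolated)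
17 | 5-[(2E)-1,4-bis[(tert-butyldimethylsilyl)oxy]-3-{2-[(4aS,8aS)-2,5,5,8a-tetramethyl-3,4,4a,5,6,7,8,8a-octahydronaphthalen-1-yl]ethyl}but-2-en-1-yl]-4-methylfuran-2(5H)-one, mixture of diastereomers at the two new centres | CC1=CC(=O)OC1C(O[Si](C)(C)C(C)(C)C)/C=C(/CO[Si](C)(C)C(C)(C)C)CCC1=C(C)CC[C@H]2C(C)(C)CCC[C@]12C | intermediate (not isolated)
18 | (5Z)-5-[(2E)-4-[(tert-butyldimethylsilyl)oxy]-3-{2-[(4aS,8aS)-2,5,5,8a-tetramethyl-3,4,4a,5,6,7,8,8a-octahydronaphthalen-1-yl]ethyl}but-2-en-1-ylidene]-4-methylfuran-2(5H)-one | CC1=CC(=O)O/C1=C\C=C(\CO[Si](C)(C)C(C)(C)C)CCC1=C(C)CC[C@H]2C(C)(C)CCC[C@]12C | intermediate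
19 | (5Z)-5-[(2E)-4-hydroxy-3-{2-[(4aS,8aS)-2,5,5,8a-tetramethyl-3,4,4a,5,6,7,8,8a-octahydronaphthalen-1-yl]ethyl}but-2-en-1-ylidene]-4-methylfuran-2(5H)-one | CC1=CC(=O)O/C1=C\C=C(\CO)CCC1=C(C)CC[C@H]2C(C)(C)CCC[C@]12C | target

## Step count and risks

Total step count: 9 steps. Longest linear sequence: 7 steps from 1 (steps 1, 2, 5, 6, 7, 8, 9); the triflate branch (steps 3 and 4) is 2 steps.

**Step 2 (key step, proposed new method).** Most likely failure modes:
- Protonation at the alkylidenecyclopropane instead of the terminal alkene, which would open the three-membered ring before any ring closure.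
- Interruption of the cascade after ring A by proton loss.
- Ring expansion of the C8 cation towards a cyclobutane or its capture as a tertiary chloride that does not funnel onward at low temperature.
- Incomplete face discrimination by the chiral acid, which would lower the enantiomeric purity of everything downstream.

Fallback (known chemistry; a carboxylate-terminated cyclisation replaces the strain-release terminator): it sets out from 1 and comes back to the route at 5. Wittig reaction of 1 with the ylide from (2-carboxyethyl)triphenylphosphonium bromide (NaN(SiMe3)2, THF) should give (3E,7E)-4,8,12-trimethyltrideca-3,7,11-trienoic acid F1, together with its 3Z isomer, which the next step does not convert. Enzymatic cyclisation with a squalene–hopene cyclase, in which the carboxylate captures the C8 cation, should give (+)-sclareolide F2 as a single enantiomer. Methanolysis with H2SO4 in methanol, followed by acid equilibration of the alkene isomers (catalytic HI, benzene), should give the C8=C9 ester methyl 2-[(4aS,8aS)-2,5,5,8a-tetramethyl-3,4,4a,5,6,7,8,8a-octahydronaphthalen-1-yl]acetate F3. LiAlH4 reduction should give 2-[(4aS,8aS)-2,5,5,8a-tetramethyl-3,4,4a,5,6,7,8,8a-octahydronaphthalen-1-yl]ethanol F4, and Appel chlorination (PPh3, CCl4) then gives 5.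

**Step 5.** Most likely failure modes: sluggish magnesium insertion into the primary chloride with Wurtz-type dimerisation; and, in the coupling, reduction or homocoupling of the triflate, addition of the Grignard reagent to the ester, or erosion of the alkene geometry.

Fallback (acylation and carbonyl olefination replace the cross-coupling, and triflate 10 is no longer needed): it sets out from 5 and comes back at 12. Finkelstein exchange (NaI, acetone, reflux) should give (4aS,8aS)-5-(2-iodoethyl)-1,1,4a,6-tetramethyl-1,2,3,4,4a,7,8,8a-octahydronaphthalene F5. Iodine–lithium exchange (t-BuLi, Et2O, −78 °C) and acylation of the resulting alkyllithium with 2-[(tert-butyldimethylsilyl)oxy]-N-methoxy-N-methylacetamide should give 1-[(tert-butyldimethylsilyl)oxy]-4-[(4aS,8aS)-2,5,5,8a-tetramethyl-3,4,4a,5,6,7,8,8a-octahydronaphthalen-1-yl]butan-2-one F6. Wittig reaction of F6 with ethyl (triphenylphosphoranylidene)acetate (toluene, 90 °C) should give 12, the α-silyloxy group directing the ester trans to C16.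

**Step 8.** Most likely failure modes: conjugate addition of the silyloxyfuran to the enal instead of 1,2-addition; soft enolisation of the enal towards C12 or C16; incomplete elimination; and base-induced isomerisation of the C13=C14 alkene in the extended conjugated product.

Fallback (cross-coupling and cycloisomerisation replace the aldol condensation): it sets out from 14 and comes back at 18. Corey–Fuchs homologation (CBr4, PPh3, CH2Cl2, 0 °C) should give the dibromodiene tert-butyl{[(2E)-5,5-dibromo-2-{2-[(4aS,8aS)-2,5,5,8a-tetramethyl-3,4,4a,5,6,7,8,8a-octahydronaphthalen-1-yl]ethyl}penta-2,4-dien-1-yl]oxy}dimethylsilane F7. Treatment with n-BuLi (2 equiv, THF, −78 °C) and then water should give the enyne tert-butyldimethyl{[(2E)-2-{2-[(4aS,8aS)-2,5,5,8a-tetramethyl-3,4,4a,5,6,7,8,8a-octahydronaphthalen-1-yl]ethyl}pent-2-en-4-yn-1-yl]oxy}silane F8. Sonogashira coupling of F8 with (Z)-3-iodobut-2-enoic acid (Pd(PPh3)4, CuI, Et3N, MeCN, rt) is followed in the same flask by 5-exo-dig addition of the carboxylate to the alkyne, which should give 18 with the Z geometry that results from anti addition.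

## Further compounds

F1 | step 2 | (3E,7E)-4,8,12-trimethyltrideca-3,7,11-trienoic acid | CC(C)=CCC/C(C)=C/CC/C(C)=C/CC(=O)O
F2 | step 2 | (+)-sclareolide, (3aR,5aS,9aS,9bR)-3a,6,6,9a-tetramethyldecahydronaphtho[2,1-b]furan-2(1H)-one | C[C@]12CCCC([C@@H]1CC[C@@]3([C@@H]2CC(=O)O3)C)(C)C
F3 | step 2 | methyl 2-[(4aS,8aS)-2,5,5,8a-tetramethyl-3,4,4a,5,6,7,8,8a-octahydronaphthalen-1-yl]acetate | COC(=O)CC1=C(C)CC[C@H]2C(C)(C)CCC[C@]12C
F4 | step 2 | 2-[(4aS,8aS)-2,5,5,8a-tetramethyl-3,4,4a,5,6,7,8,8a-octahydronaphthalen-1-yl]ethanol | OCCC1=C(C)CC[C@H]2C(C)(C)CCC[C@]12C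
F5 | step 5 | (4aS,8aS)-5-(2-iodoethyl)-1,1,4a,6-tetramethyl-1,2,3,4,4a,7,8,8a-octahydronaphthalene | ICCC1=C(C)CC[C@H]2C(C)(C)CCC[C@]12C
F6 | step 5 | 1-[(tert-butyldimethylsilyl)oxy]-4-[(4aS,8aS)-2,5,5,8a-tetramethyl-3,4,4a,5,6,7,8,8a-octahydronaphthalen-1-yl]butan-2-one | CC(C)(C)[Si](C)(C)OCC(=O)CCC1=C(C)CC[C@H]2C(C)(C)CCC[C@]12C
F7 | step 8 | tert-butyl{[(2E)-5,5-dibromo-2-{2-[(4aS,8aS)-2,5,5,8a-tetramethyl-3,4,4a,5,6,7,8,8a-octahydronaphthalen-1-yl]ethyl}penta-2,4-dien-1-yl]oxy}dimethylsilane | BrC(Br)=C/C=C(/CO[Si](C)(C)C(C)(C)C)CCC1=C(C)CC[C@H]2C(C)(C)CCC[C@]12C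
F8 | step 8 | tert-butyldimethyl{[(2E)-2-{2-[(4aS,8aS)-2,5,5,8a-tetramethyl-3,4,4a,5,6,7,8,8a-octahydronaphthalen-1-yl]ethyl}pent-2-en-4-yn-1-yl]oxy}silane | C#C/C=C(/CO[Si](C)(C)C(C)(C)C)CCC1=C(C)CC[C@H]2C(C)(C)CCC[C@]12C
A1 | alternative 1 | (+)-sclareolide, (3aR,5aS,9aS,9bR)-3a,6,6,9a-tetramethyldecahydronaphtho[2,1-b]furan-2(1H)-one | C[C@]12CCCC([C@@H]1CC[C@@]3([C@@H]2CC(=O)O3)C)(C)C
A2 | alternative 1 | (4aS,8aS)-5-(2-bromoethyl)-1,1,4a,6-tetramethyl-1,2,3,4,4a,7,8,8a-octahydronaphthalene | BrCCC1=C(C)CC[C@H]2C(C)(C)CCC[C@]12C
A3 | alternative 2 | (S)-Wieland–Miescher ketone, (8aS)-8a-methyl-3,4,8,8a-tetrahydronaphthalene-1,6(2H,7H)-dione | C[C@]12CCC(=O)C=C1CCCC2=O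
A4 | alternative 2 | (4aS,8aS)-2,5,5,8a-tetramethyloctahydronaphthalen-1(2H)-one, C2 epimers | CC1CC[C@H]2C(C)(C)CCC[C@]2(C)C1=O
A5 | alternative 2 | (4aS,8aS)-2,5,5,8a-tetramethyl-3,4,4a,5,6,7,8,8a-octahydronaphthalen-1-yl trifluoromethanesulfonate | O=S(=O)(OC1=C(C)CC[C@H]2C(C)(C)CCC[C@]12C)C(F)(F)F
A6 | alternative 3 | (3S)-3-[(3E)-7-cyclopropylidene-4-methyloct-3-en-1-yl]-2,2-dimethyloxirane | CC1(C)O[C@H]1CC/C(C)=C/CCC(C)=C1CC1
A7 | alternative 3 | 3β-hydroxy derivative of 5, (2S,4aS,8aR)-5-(2-chloroethyl)-1,1,4a,6-tetramethyl-1,2,3,4,4a,7,8,8a-octahydronaphthalen-2-ol | ClCCC1=C(C)CC[C@H]2C(C)(C)[C@@H](O)CC[C@]12C
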